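Reckon the occupancy of the second catalyst first. Product comes from coupling partner acting on catalyst intermediate, which forms reversibly from second catalyst and open intermediate, and free catalyst supplies open intermediate from starting material.

- red: starting material 0.81 M; coupling partner 0.891 M; free catalyst 0.41 mM; second catalyst 5.2 mM; temperature 5 °C; time 8.0 min
- grey: starting material 0.81 M; coupling partner 0.891 M; free catalyst 0.41 mM; second catalyst 5.2 mM; temperature 25 °C; time 8.0 min

- which flask leads in amount of product, in percent of the starting material charged ("all alike" within 1.5 percentage points) (red / grey / all alike)
- how much product is there at the end, in percent of the starting material charged: red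
- how much product is there at the end, in percent of the starting material charged: grey

- at 25 °C the constants are as listed, elsewhere as the activation energies and enthalpies make them

    starting material + free catalyst ⇌ free catalyst + open intermediate (K1 = 9.1, k1 = 29 M⁻¹ s⁻¹, Ea1 = 40.0 kJ mol⁻¹, ΔH1 = −53.0 kJ mol⁻¹)
    second catalyst + open intermediate ⇌ catalyst intermediate (K2 = 0.11 M⁻¹, k2 = 0.94 M⁻¹ s⁻¹, Ea2 = 39.0 kJ mol⁻¹, ΔH2 = −89.0 kJ mol⁻¹)
    coupling partner + catalyst intermediate → second catalyst + product (k3 = 1.6 M⁻¹ s⁻¹, Ea3 = 53.0 kJ mol⁻¹)
    free catalyst ⇌ dormant form (K4 = 0.68, k4 = 8.1 × 10⁻⁴ s⁻¹, Ea4 = 100 kJ mol⁻¹, ΔH4 = 22.0 kJ mol⁻¹)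
    free catalyst + product → spent catalyst A (k5 = 0.0021 M⁻¹ s⁻¹, Ea5 = 78.0 kJ mol⁻¹)
    second catalyst → spent catalyst B (k6 = 0.0014 s⁻¹, Ea6 = 94.0 kJ mol⁻¹)
    (constants at 25 °C)

I took occupancy as c(catalyst intermediate) over c(second catalyst) and reckoned it two ways, both at the time-averaged c(open intermediate). In red the opening equilibrium constant rose to 42.3. The opening approached equilibrium at first order, at 0.229 min⁻¹ in red and 0.792 min⁻¹ in grey. Averaged over the time, that gave c(open intermediate) of 0.428 M in red and 0.615 M in grey.

The first way held binding at equilibrium, so occupancy was the binding constant times c(open intermediate): 0.623 in red, 0.0676 in grey. The second way took catalyst intermediate at steady state, so occupancy was c(open intermediate) over Km. Km, 1.70 M in red and 10.6 M in grey, is the Michaelis constant of the second catalyst: the reciprocal binding constant plus the coupling rate over the binding rate constant. That gave 0.252 in red and 0.0580 in grey.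

In grey the two ways stayed close, because catalyst intermediate fell back at 8.55 s⁻¹, faster than it coupled at 1.43 s⁻¹. In red they parted, because coupling at 0.306 s⁻¹ outran falling back at 0.209 s⁻¹. The equilibrium in red was being drained, so the first way cheated there, and I kept the second.

For the yield I multiplied the coupling rate, c(second catalyst) as charged, the bound share c(open intermediate)/(Km + c(open intermediate)), the time, and the mean surviving share of second catalyst. Deactivation ran at 0.00550 min⁻¹ in red and 0.0840 min⁻¹ in grey, so that share was 0.978 in red and 0.728 in grey. The first round gave 18.6% in red and 17.5% in grey.

Product had left the pool, though, so I took half of each first answer off the mean c(open intermediate), leaving 0.353 M in red and 0.544 M in grey, and went round again. Red came to 15.9% and grey to 15.6%, which made my call all alike.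

The forecast gave 16.5% for red and 13.5% for grey and named red as the leader, on the ground that “the exothermic binding holds far more catalyst as intermediate and the second catalyst barely dies, which outweighs the slower opening and slower coupling”. There it differed from me: it put red ahead by 3 percentage points, while I found the flasks level.

The simulation gave all alike, with 15.5% in red and 14.5% in grey.

At the end of grey, the net making of catalyst intermediate stood to its net loss at a ratio of 0.999. With open intermediate as it stood at 8.00 min, Km gave occupancy 0.316 in red against a reading of 0.344, and 0.0583 in grey against a reading of 0.0594.

I reckoned the same way for the grey flask read at 2.0 min. Its mean c(open intermediate) reckoned to 0.364 M, so Km gave occupancy 0.0343 and a first round of 3.35%. The simulation gave 3.09%.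

All constants were drawn at random within sensible limits; what happens was integrated by code.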